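**Plan**

- Retrosynthesis: the sulfate O–S bond is cut first, then the ring A–ring B biaryl bond (the ring A carbon next to the sulfated oxygen to C3 of ring B), then the ring B–ring C biaryl bond.
- Forward: two 2,4,6-tribenzyloxyphenyl units are joined by Suzuki–Miyaura coupling (rings B and C), one C–H of that biphenyl is plumbated, and the lead-bound biphenyl is transferred to the ortho carbon of 3,5-dibenzyloxyphenol (ring A). No ring is built; three phloroglucinol rings are only joined.
- Enabling feature: the sulfated oxygen of ring A sits on the carbon ortho to the A–B bond, and rings B and C form a 2,2',4,4',6,6'-hexaoxygenated biphenyl whose C3, C5, C3' and C5' are equivalent. The one free OH of ring A can therefore steer the arylation to its own ortho carbon and is left as the only unprotected oxygen, ready for sulfation.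
- Stereochemistry: there is no stereocentre. The A–B axis is formed without control (racemic if configurationally stable); the B–C axis is not stereogenic because ring C is symmetric.

Key step: step 5

Remark: the target is drawn as the free hydrogen sulfate. Because aryl hydrogen sulfates of polyphenols hydrolyse easily, the compound is assumed to be isolated and stored as its ammonium salt and converted into the acid form only in a last cold ion exchange. Compounds 1 and 7 are taken to be catalogue chemicals.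

**Route**

Step 1
Reactants: 1 1,3,5-tribenzyloxybenzene
Product: 2 2-iodo-1,3,5-tribenzyloxybenzene
Conditions: N-iodosuccinimide (1.0 equiv), MeCN/CH2Cl2, 0 °C to rt, dark
Reagents that add atoms: N-iodosuccinimide, O=C1CCC(=O)N1I
Why: Electrophilic aromatic iodination of a strongly activated trialkoxybenzene whose three C–H positions are equivalent; one equivalent of reagent at low temperature and the deactivating iodine should hold the reaction at the mono-iodide.

Step 2
Reactants: 2 2-iodo-1,3,5-tribenzyloxybenzene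
Product: 4 2-(2,4,6-tribenzyloxyphenyl)-4,4,5,5-tetramethyl-1,3,2-dioxaborolane, via arylmagnesium chloride 3 (not isolated)
Conditions: iPrMgCl·LiCl (1.1 equiv), THF, 0 °C to rt; then 2-isopropoxy-4,4,5,5-tetramethyl-1,3,2-dioxaborolane (1.5 equiv), 0 °C to rt; aq. NH4Cl
Reagents that add atoms: 2-isopropoxy-4,4,5,5-tetramethyl-1,3,2-dioxaborolane, CC(C)OB1OC(C)(C)C(C)(C)O1; isopropylmagnesium chloride–lithium chloride, CC(C)[Mg]Cl.[Li+].[Cl-] (supplies Mg and Cl of intermediate 3 only)
Why: Iodine–magnesium exchange with the turbo Grignard reagent is helped by the two flanking benzyloxy groups, and trapping with the isopropoxy borate gives a pinacol boronate that resists protodeboronation better than the free 2,6-dialkoxyarylboronic acid.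

Step 3
Reactants: 2 2-iodo-1,3,5-tribenzyloxybenzene; 4 2-(2,4,6-tribenzyloxyphenyl)-4,4,5,5-tetramethyl-1,3,2-dioxaborolane (1.3 equiv)
Product: 5 2,2',4,4',6,6'-hexabenzyloxybiphenyl
Conditions: Pd(OAc)2 (5 mol%), SPhos (2-dicyclohexylphosphino-2',6'-dimethoxybiphenyl, 10 mol%), K3PO4 (3 equiv), toluene/H2O 10:1, 100 °C
Reagents that add atoms: none
Why: Suzuki–Miyaura coupling through a zerovalent palladium/divalent palladium cycle; the bulky electron-rich SPhos ligand is well suited to tetra-ortho-substituted biaryls and 2,6-dialkoxyaryl boron partners, and K3PO4 with little water limits protodeboronation.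

Step 4
Reactants: 5 2,2',4,4',6,6'-hexabenzyloxybiphenyl
Product: 6 [2,4,6-tribenzyloxy-3-(2,4,6-tribenzyloxyphenyl)phenyl]lead triacetate
Conditions: Pb(OAc)4 (0.8 equiv, freed of acetic acid), CHCl3, rt, dark; filtration through Celite, concentration, used crude (unreacted 5 is carried along and recovered after step 5)
Reagents that add atoms: lead tetraacetate, CC(=O)O[Pb](OC(C)=O)(OC(C)=O)OC(C)=O
Why: Direct electrophilic aromatic plumbation by Pb(OAc)4 (tetravalent lead) at a carbon flanked by two alkoxy groups, as known for 1,3,5-trimethoxybenzene; the four C–H positions of 5 are equivalent, so any mono-plumbation gives the right connectivity, and a deficit of reagent limits a second plumbation on the other ring.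

Step 5
Reactants: 6 [2,4,6-tribenzyloxy-3-(2,4,6-tribenzyloxyphenyl)phenyl]lead triacetate; 7 3,5-dibenzyloxyphenol (1.5 equiv)
Product: 10 2-[2,4,6-tribenzyloxy-3-(2,4,6-tribenzyloxyphenyl)phenyl]-3,5-dibenzyloxyphenol, via aryloxy(aryl)lead diacetate 8 (not isolated), via 6-arylcyclohexa-2,4-dienone 9 (not isolated)
Conditions: pyridine (3 equiv), CHCl3, 40 to 60 °C
Reagents that add atoms: none
Why: Pyridine-assisted exchange of one acetate on tetravalent lead for the phenoxide of 7 gives 8, whose aryl group migrates from lead to the ortho carbon of the bound phenoxide in a ligand coupling with loss of Pb(OAc)2 (divalent lead), and dienone 9 tautomerises to phenol 10. The closest known reaction type is the Pinhey ortho-arylation of phenols by aryllead triacetates, which is established for electron-rich 3,5-disubstituted phenols and for the equally hindered 2,4,6-trimethoxyphenyl lead reagent. No ring closes and no stereocentre is set; the new A–B axis forms without control. The step needs ortho rather than para C–C bond formation, and delivery from the O–Pb bond secures this because the two ortho carbons of 7 are equivalent and the para carbon is out of reach. It also needs mono- rather than 2,6-diarylation, which the excess of 7 and the shielding of the OH in 10 by the new tetra-ortho-substituted biaryl should secure.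

Step 6
Reactants: 10 2-[2,4,6-tribenzyloxy-3-(2,4,6-tribenzyloxyphenyl)phenyl]-3,5-dibenzyloxyphenol
Product: 11 2-[2,4,6-tribenzyloxy-3-(2,4,6-tribenzyloxyphenyl)phenyl]-3,5-dibenzyloxyphenyl 2,2,2-trichloroethyl sulfate
Conditions: Cl3CCH2OSO2Cl (1.5 equiv), Et3N (1.5 equiv), 4-dimethylaminopyridine (1 equiv), THF, 0 °C to rt
Reagents that add atoms: 2,2,2-trichloroethyl chlorosulfate, ClS(=O)(=O)OCC(Cl)(Cl)Cl
Why: O-sulfonylation of the single free phenol by a chlorosulfate ester under nucleophilic catalysis (trichloroethyl-protected sulfate method) gives a neutral sulfate diester that can be chromatographed and carries the sulfate safely to the last stage.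

Step 7
Reactants: 11 2-[2,4,6-tribenzyloxy-3-(2,4,6-tribenzyloxyphenyl)phenyl]-3,5-dibenzyloxyphenyl 2,2,2-trichloroethyl sulfate
Product: 12 ammonium 2-[2,4,6-trihydroxy-3-(2,4,6-trihydroxyphenyl)phenyl]-3,5-dihydroxyphenyl sulfate
Conditions: 10% Pd/C, HCO2NH4 (20 equiv), MeOH/THF, rt; then H2 (1 atm), rt; filtration, Sephadex LH-20 (MeOH)
Reagents that add atoms: ammonium formate, [NH4+].[O-]C=O (supplies the ammonium counter-ion)
Why: Palladium with formate cleaves the trichloroethyl ester by C–Cl insertion and β-elimination of the sulfate, the same catalyst removes the eight benzyl ethers by hydrogenolysis, and the aryl sulfate monoester anion is inert to hydrogenolysis and protected from acid hydrolysis by the ammonium formate buffer.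

Step 8
Reactants: 12 ammonium 2-[2,4,6-trihydroxy-3-(2,4,6-trihydroxyphenyl)phenyl]-3,5-dihydroxyphenyl sulfate
Product: 13 2-[2,4,6-trihydroxy-3-(2,4,6-trihydroxyphenyl)phenyl]-3,5-dihydroxyphenyl hydrogen sulfate (CNP0244954.0)
Conditions: sulfonic acid cation-exchange resin (H+ form), H2O/MeOH, 0 °C; immediate freeze-drying
Reagents that add atoms: none
Why: Plain cation exchange of ammonium for a proton; working cold, dilute and briefly should keep the electron-rich aryl hydrogen sulfate from autocatalytic hydrolysis.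

**Compound list**

1 | 1,3,5-tribenzyloxybenzene | c1c(OCc2ccccc2)cc(OCc2ccccc2)cc1OCc1ccccc1 | starting material
2 | 2-iodo-1,3,5-tribenzyloxybenzene | Ic1c(OCc2ccccc2)cc(OCc2ccccc2)cc1OCc1ccccc1 | intermediate
3 | (2,4,6-tribenzyloxyphenyl)magnesium chloride | Cl[Mg]c1c(OCc2ccccc2)cc(OCc2ccccc2)cc1OCc1ccccc1 | intermediate (not isolated)
4 | 2-(2,4,6-tribenzyloxyphenyl)-4,4,5,5-tetramethyl-1,3,2-dioxaborolane | CC1(C)OB(OC1(C)C)c1c(OCc2ccccc2)cc(OCc2ccccc2)cc1OCc1ccccc1 | intermediate
5 | 2,2',4,4',6,6'-hexabenzyloxybiphenyl | C(c1ccccc1)Oc1cc(OCc2ccccc2)cc(OCc2ccccc2)c1-c1c(OCc2ccccc2)cc(OCc2ccccc2)cc1OCc1ccccc1 | intermediate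
6 | [2,4,6-tribenzyloxy-3-(2,4,6-tribenzyloxyphenyl)phenyl]lead triacetate | C(c1ccccc1)Oc1cc(OCc2ccccc2)cc(OCc2ccccc2)c1-c1c(OCc2ccccc2)c([Pb](OC(C)=O)(OC(C)=O)OC(C)=O)c(OCc2ccccc2)cc1OCc1ccccc1 | intermediate
7 | 3,5-dibenzyloxyphenol | Oc1cc(OCc2ccccc2)cc(OCc2ccccc2)c1 | starting material
8 | (3,5-dibenzyloxyphenoxy)[2,4,6-tribenzyloxy-3-(2,4,6-tribenzyloxyphenyl)phenyl]lead diacetate | CC(=O)O[Pb](OC(C)=O)(Oc1cc(OCc2ccccc2)cc(OCc2ccccc2)c1)c1c(OCc2ccccc2)cc(OCc2ccccc2)c(-c2c(OCc3ccccc3)cc(OCc3ccccc3)cc2OCc2ccccc2)c1OCc1ccccc1 | intermediate (not isolated)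
9 | 6-[2,4,6-tribenzyloxy-3-(2,4,6-tribenzyloxyphenyl)phenyl]-3,5-dibenzyloxycyclohexa-2,4-dien-1-one (racemic at C6) | O=C1C=C(OCc2ccccc2)C=C(OCc2ccccc2)C1c1c(OCc2ccccc2)cc(OCc2ccccc2)c(-c2c(OCc3ccccc3)cc(OCc3ccccc3)cc2OCc2ccccc2)c1OCc1ccccc1 | intermediate (not isolated)
10 | 2-[2,4,6-tribenzyloxy-3-(2,4,6-tribenzyloxyphenyl)phenyl]-3,5-dibenzyloxyphenol | C(c1ccccc1)Oc1cc(OCc2ccccc2)cc(OCc2ccccc2)c1-c1c(OCc2ccccc2)c(-c2c(O)cc(OCc3ccccc3)cc2OCc2ccccc2)c(OCc2ccccc2)cc1OCc1ccccc1 | intermediate
11 | 2-[2,4,6-tribenzyloxy-3-(2,4,6-tribenzyloxyphenyl)phenyl]-3,5-dibenzyloxyphenyl 2,2,2-trichloroethyl sulfate | C(c1ccccc1)Oc1cc(OCc2ccccc2)cc(OCc2ccccc2)c1-c1c(OCc2ccccc2)c(-c2c(OS(=O)(=O)OCC(Cl)(Cl)Cl)cc(OCc3ccccc3)cc2OCc2ccccc2)c(OCc2ccccc2)cc1OCc1ccccc1 | intermediate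
12 | ammonium 2-[2,4,6-trihydroxy-3-(2,4,6-trihydroxyphenyl)phenyl]-3,5-dihydroxyphenyl sulfate | [NH4+].[O-]S(=O)(=O)Oc1cc(O)cc(O)c1-c1c(O)cc(O)c(-c2c(O)cc(O)cc2O)c1O | intermediate
13 | 2-[2,4,6-trihydroxy-3-(2,4,6-trihydroxyphenyl)phenyl]-3,5-dihydroxyphenyl hydrogen sulfate (CNP0244954.0) | O=S(=O)(O)Oc1cc(O)cc(O)c1-c1c(O)cc(O)c(-c2c(O)cc(O)cc2O)c1O | target

**Count and risks**

Total step count: 8. Longest linear sequence: 8 steps (1 to 13); 7 enters at step 5.

Steps most likely to fail:

1. Step 5 (key step). The aryl transfer on lead between two hindered partners may be slow. It could then give way to protodeplumbation of 6, oxidation of the electron-rich phenol by tetravalent lead, or a second arylation at the other ortho carbon. The fallback sets out from 7 and 5 and comes back at 10. It makes the A–B bond by Suzuki–Miyaura coupling, with the ring A oxygen masked as a carbamate that directs metalation to its own ortho carbon.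
   - 7 with ClCONEt2 and NaH in THF should give 3,5-dibenzyloxyphenyl N,N-diethylcarbamate F1.
   - sBuLi/TMEDA in THF at −78 °C lithiates between the carbamate and a benzyloxy group; quenching with the isopropoxy pinacol borate should give 3,5-dibenzyloxy-2-(4,4,5,5-tetramethyl-1,3,2-dioxaborolan-2-yl)phenyl N,N-diethylcarbamate F2.
   - In parallel, 5 with N-bromosuccinimide (1 equiv) in CH2Cl2 at 0 °C should give 3-bromo-2,2',4,4',6,6'-hexabenzyloxybiphenyl F3, which can be separated from 5 by chromatography.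
   - Coupling F2 with F3 using Pd(OAc)2, SPhos and K3PO4 in toluene/H2O at 100 °C should give 2-[2,4,6-tribenzyloxy-3-(2,4,6-tribenzyloxyphenyl)phenyl]-3,5-dibenzyloxyphenyl N,N-diethylcarbamate F4.
   - LiAlH4 in THF at reflux removes the carbamate and returns phenol 10.

2. Step 4. Plumbation may not stop cleanly: a second lead may enter the other ring, the arene or a benzyl ether may be oxidised, and the crude reagent may protodeplumbate on handling, since it cannot be purified. The fallback sets out from 5 and comes back at 6. It fixes the site on a stable, chromatographable intermediate and forms the C–Pb bond by transmetalation.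
   - 5 with N-iodosuccinimide (1 equiv) in CH2Cl2 at 0 °C should give 3-iodo-2,2',4,4',6,6'-hexabenzyloxybiphenyl F5.
   - Iodine–magnesium exchange with iPrMgCl·LiCl in THF and quenching with Bu3SnCl should give tributyl[2,4,6-tribenzyloxy-3-(2,4,6-tribenzyloxyphenyl)phenyl]stannane F6.
   - Tin–lead exchange with Pb(OAc)4 and catalytic Hg(OCOCF3)2 in CHCl3 at rt delivers 6 free of unreacted 5 and of excess oxidant.

3. Step 7. The trichloroethyl group may be only partly dechlorinated to chloroethyl sulfates that no longer fragment, or the sulfate may be lost by acid hydrolysis while eight benzyl ethers are slowly removed. The fallback sets out from 11 and comes back at 12. It separates the two events.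
   - Zinc dust and HCO2NH4 in MeOH/THF at rt remove the trichloroethyl group by reductive β-elimination, which should give ammonium 2-[2,4,6-tribenzyloxy-3-(2,4,6-tribenzyloxyphenyl)phenyl]-3,5-dibenzyloxyphenyl sulfate F7.
   - Hydrogenolysis of F7 with H2 (1 atm) over Pd/C in MeOH/THF containing a trace of NH3 then gives 12.

Further compounds
F1 | step 5 | 3,5-dibenzyloxyphenyl N,N-diethylcarbamate | CCN(CC)C(=O)Oc1cc(OCc2ccccc2)cc(OCc2ccccc2)c1
F2 | step 5 | 3,5-dibenzyloxy-2-(4,4,5,5-tetramethyl-1,3,2-dioxaborolan-2-yl)phenyl N,N-diethylcarbamate | CCN(CC)C(=O)Oc1cc(OCc2ccccc2)cc(OCc2ccccc2)c1B1OC(C)(C)C(C)(C)O1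
F3 | step 5 | 3-bromo-2,2',4,4',6,6'-hexabenzyloxybiphenyl | Brc1c(OCc2ccccc2)cc(OCc2ccccc2)c(-c2c(OCc3ccccc3)cc(OCc3ccccc3)cc2OCc2ccccc2)c1OCc1ccccc1
F4 | step 5 | 2-[2,4,6-tribenzyloxy-3-(2,4,6-tribenzyloxyphenyl)phenyl]-3,5-dibenzyloxyphenyl N,N-diethylcarbamate | CCN(CC)C(=O)Oc1cc(OCc2ccccc2)cc(OCc2ccccc2)c1-c1c(OCc2ccccc2)cc(OCc2ccccc2)c(-c2c(OCc3ccccc3)cc(OCc3ccccc3)cc2OCc2ccccc2)c1OCc1ccccc1
F5 | step 4 | 3-iodo-2,2',4,4',6,6'-hexabenzyloxybiphenyl | Ic1c(OCc2ccccc2)cc(OCc2ccccc2)c(-c2c(OCc3ccccc3)cc(OCc3ccccc3)cc2OCc2ccccc2)c1OCc1ccccc1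
F6 | step 4 | tributyl[2,4,6-tribenzyloxy-3-(2,4,6-tribenzyloxyphenyl)phenyl]stannane | CCCC[Sn](CCCC)(CCCC)c1c(OCc2ccccc2)cc(OCc2ccccc2)c(-c2c(OCc3ccccc3)cc(OCc3ccccc3)cc2OCc2ccccc2)c1OCc1ccccc1
F7 | step 7 | ammonium 2-[2,4,6-tribenzyloxy-3-(2,4,6-tribenzyloxyphenyl)phenyl]-3,5-dibenzyloxyphenyl sulfate | [NH4+].[O-]S(=O)(=O)Oc1cc(OCc2ccccc2)cc(OCc2ccccc2)c1-c1c(OCc2ccccc2)cc(OCc2ccccc2)c(-c2c(OCc3ccccc3)cc(OCc3ccccc3)cc2OCc2ccccc2)c1OCc1ccccc1
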